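## Analysis of the target

Compound 24 is isorhamnetin with a 1-(4-hydroxy-3,5-dimethoxyphenyl)ethyl group at C8. It is a 4H-chromen-4-one in which ring A (C4a to C8a) carries hydroxyls at C5 and C7, ring C carries the C4 carbonyl and the 3-hydroxyl, and ring B at C2 is 4-hydroxy-3-methoxyphenyl. The methine carbon that joins C8, a methyl group and the syringyl carbon C1'' is the only stereocentre. It is R, because C8, flanked by the oxygen-bearing C7 and C8a, outranks C1''. There is therefore no relative configuration to set, only one absolute configuration, and it is defined by nothing more than the difference between two electron-rich aryl groups. The sensitive elements are the five free phenolic or enolic hydroxyls (air oxidation, chelation through the 3-hydroxy and 5-hydroxy ketone units) and three aryl methyl ethers that must outlast every deprotection. The doubly benzylic methine on a phloroglucinol-type ring is also sensitive: strong acid can cleave or racemise it by ipso-protonation and retro-Friedel–Crafts loss, although it cannot enolise towards C4 because C8 is meta to C4a. The synthesis is hard for three reasons: a catalyst has little to choose between the two aryl groups, the methine sits in the congested pocket between O1 and O7, and ring A must be elaborated so that the side chain ends at C8 rather than C6, which means telling O1 apart from O5 and O7. The route rests on one observation: one oxidation level up, the methine carbon, its methyl group, C8 and the three ring A oxygens are the acetyl group and ring of 2,4,6-trihydroxyacetophenone 1, whose carbonyl-chelated hydroxyl is already distinguished from the other two. The configuration can then come from a ketone reduction, and the syringyl ring can be transferred from boron onto that carbon in a stereospecific way.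

## Retrosynthetic reasoning

**24 to 23.** The five O–benzyl bonds are cut last. Benzyl is the only temporary group used on oxygen at the end because hydrogenolysis leaves the three methyl ethers, the chromone and the methine untouched, so 24 is released under neutral conditions.

**23 to 21 to 20, then to 17 and 19.** Ring C is opened at O1–C2 and then at C2–C3. The forward sequence is O-aroylation of the ring A phenol, base-induced acyl transfer from oxygen to the ketone α-carbon (Baker–Venkataraman) and acid cyclodehydration through hemiketal 22. The C3 oxygen is carried in as a benzyloxy group on the α-carbon of ketone 17, so no late oxidation of a flavone is needed near the oxidisable methine. A chalcone oxidation route was not used because a 5-oxygenated ring A diverts it towards aurones. Acid chloride 19 comes in one step from acid 18.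

**17 to 16 to 15 to 13.** The C3–C4 bond is cut to aldehyde 15 and a benzyloxymethyl carbon nucleophile, with re-oxidation of carbinol 16. The C4a–C4 bond is cut by an ortho-formylation of phenol 13. This is where regiochemistry on ring A is decided. The only free phenol of 13 is the oxygen that becomes O1, and formylation directed by it can only reach the single open ortho position. That places the side chain at C8 and leaves the C–H between the two benzyloxy groups (future C6) alone.

**13 to 12 to 11.** Phenol 13 arises from methoxymethyl ether 12 by mild acetal cleavage. Ether 12 arises from tertiary boronic ester 11 by replacing boron with hydrogen with retention. Boron is only a traceless handle; its removal must not pass through a free carbanion.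

**11 to 5 and 8 (key disconnection).** The bond from the methine carbon to C1'' is cut. It is cut there, and not at the bond to C8, for two reasons. The ring A half is then a carbinol derivative of the commercially differentiated acetophenone, so the configuration is stored in a C–O bond made by reduction. The partner 8 is a simple aryl boronate with an unhindered boron. The forward reaction must deprotonate carbamate 5 at the benzylic carbon with retention (9), capture 9 on boron with retention (10), and shift the syringyl group to carbon with inversion. The step is stereospecific, not selective, so the similarity of the two arenes no longer matters.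

**5 to 4 to 3 to 2 to 1.** The carbamate comes from alcohol 4, and 4 from ketone 3 by oxazaborolidine-catalysed reduction. The protecting pattern of 3 follows from the chelation in 1: the two hydroxyls not held by the carbonyl are benzylated (2) and the remaining chelated one receives the methoxymethyl group. That oxygen is thereby marked as the future O1.

**8 to 7 to 6.** The boronate is cut at C–B (palladium-catalysed borylation of bromide 7), and 7 at its benzyl ether to the commercial bromophenol 6.

## Alternatives that were turned down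

**Alternative 1: benzoin-type closure of ring C across C3–C4.**
- Disconnection and key step: C3–C4 is cut, leading to dialdehyde A1. In A1 the ring A formyl group is the future C4, and the phenol oxygen carries a 1-aryl-2-oxoethyl unit (future C2 and C3). A triazolium-derived N-heterocyclic carbene would convert the ring A aldehyde into an acyl anion equivalent that adds to the aliphatic aldehyde, closing the six-membered ring as dihydroflavonol A2.
- For it: the closure is nearly neutral, it brings O3 in unprotected, and it avoids the strong base and the acid of steps 15 and 16 near the acid-labile methine. On mildness of ring C formation it is stronger than the chosen route.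
- Against it: A1 already contains the methine stereocentre, so the real problem still needs a separate asymmetric method. A1 is an enolisable α-aryl-α-aryloxy acetaldehyde, prone to enolisation and self-condensation, and must be made by alkylating a phenol wedged between a formyl group and the C8 side chain. The carbene should prefer the more electrophilic aliphatic aldehyde, which leads to the isomeric 4-hydroxychroman-3-one. A2 is one oxidation level too low, so a dehydrogenation has to be added on a substrate with an oxidisable doubly benzylic C–H.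
- Comparison: the chosen route spends its key step on the stereocentre and closes ring C by an acyl transfer whose regiochemistry cannot go astray.

**Alternative 2: late asymmetric hydrogenation of an 8-(1-arylvinyl)flavonol.**
- Disconnection and key step: the methine C–H and one methyl C–H are cut, leading to alkene A3. Hydrogenation with a chiral cationic complex of monovalent iridium of the type [Ir(cod)(P,N)]BArF (P,N = phosphinooxazoline) would give pentabenzyl ether A4, which is the same compound as 23.
- For it: it is the most convergent plan. The flavonol is assembled without any stereocentre to protect, the stereocentre is made one step from the end, and the total step count should be lower. On step economy it is stronger than the chosen route.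
- Against it: a 1,1-diarylethene gives the catalyst only the difference between two aryl groups. Here the alkene is buried between O1 and the 7-benzyloxy group and twisted out of conjugation. The chromone carbonyl and many ether oxygens compete for the cationic metal, and there is no free hydroxyl near the alkene to direct it. Neither the sense nor the level of induction can be predicted, and failure would consume the most advanced material.
- Comparison: the chosen route gives a configuration that is predictable from a ketone reduction, can be checked on the small alcohol 4, and is then passed on by stereospecific steps. The price is a longer linear sequence that carries the stereocentre.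

**Alternative 3: ring A grown around a chiral siloxyalkyne.**
- Disconnection and key step: ring A is cut at C8a–C8 and C6–C7. Heating cyclobutenone A5 with siloxyalkyne A6 would proceed by vinylketene formation, [2+2] addition, four-electron ring opening, six-electron closure and tautomerisation to phenol A7. In A7 the free hydroxyl is the future O1, O7 is silylated and O5 is benzylated.
- For it: the mechanism fixes the ring A substitution pattern and differentiates all three oxygens without selective protection. The stereocentre is made in a small unhindered molecule, so no bond has to be forced onto a carbon between two ortho oxygens. On that point it is stronger than step 7 of the chosen route.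
- Against it: A6 has to come from enantioenriched ester A8 by ynolate homologation under strongly basic conditions, which exposes the acidic α-aryl stereocentre to racemisation exactly where the configuration is stored. A5 is not a stock compound and siloxyalkynes are moisture-sensitive. After A7 the same formylation and ring C sequence is still required, with an extra silyl operation.
- Comparison: the chosen route starts from 1, in which every carbon and oxygen of ring A is already present and differentiated by chelation, and it creates the stereocentre by reduction instead of asking it to survive ynolate chemistry.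

Key step: step 7

## Route

Remark on the chemistry: 4-(benzyloxy)-3-methoxybenzoic acid 18 is taken as a purchased building block, and the descriptor R of the methine carbon is assigned with C8 ranking above C1''.

Step 1
Reactants: 1 2,4,6-trihydroxyacetophenone (phloroacetophenone)
Product: 2 1-[2,4-bis(benzyloxy)-6-hydroxyphenyl]ethan-1-one
Conditions: BnBr (2.1 equiv), K2CO3, DMF, rt
Reagents that add atoms: benzyl bromide, BrCc1ccccc1
Why: Williamson etherification; once the para and one ortho oxygen are alkylated, the remaining ortho hydroxyl is locked in a hydrogen bond to the acetyl carbonyl and should resist K2CO3-mediated alkylation, so the dibenzyl ether with one chelated hydroxyl is expected.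

Step 2
Reactants: 2 1-[2,4-bis(benzyloxy)-6-hydroxyphenyl]ethan-1-one
Product: 3 1-[2,4-bis(benzyloxy)-6-(methoxymethoxy)phenyl]ethan-1-one
Conditions: NaH, MOMCl, DMF, 0 °C → rt
Reagents that add atoms: chloromethyl methyl ether, COCCl
Why: Irreversible deprotonation with NaH breaks the chelate and the sodium phenoxide is alkylated by the reactive chloromethyl ether; this marks the oxygen that later becomes O1 with a group that is removable without touching benzyl or methyl ethers.

Step 3
Reactants: 3 1-[2,4-bis(benzyloxy)-6-(methoxymethoxy)phenyl]ethan-1-one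
Product: 4 (1R)-1-[2,4-bis(benzyloxy)-6-(methoxymethoxy)phenyl]ethan-1-ol
Conditions: (S)-Me-CBS (0.2 equiv), BH3·SMe2 (1.0 equiv), THF, −20 °C; MeOH
Reagents that add atoms: none
Why: Corey–Bakshi–Shibata reduction; the ketone binds to the oxazaborolidine boron anti to the bulky di-ortho-substituted aryl group and hydride is delivered within the six-membered assembly, which with the (S)-catalyst should give the R carbinol as for aryl methyl ketones in general. The alcohol is a very easily ionised benzylic alcohol and is to be worked up and chromatographed under base-buffered conditions.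

Step 4
Reactants: 4 (1R)-1-[2,4-bis(benzyloxy)-6-(methoxymethoxy)phenyl]ethan-1-ol
Product: 5 (1R)-1-[2,4-bis(benzyloxy)-6-(methoxymethoxy)phenyl]ethyl N,N-di(propan-2-yl)carbamate
Conditions: NaH, THF, 0 °C; iPr2NCOCl, 0 → 60 °C
Reagents that add atoms: N,N-diisopropylcarbamoyl chloride, CC(C)N(C(C)C)C(=O)Cl
Why: O-carbamoylation of the sodium alkoxide; the C–O bond of the stereocentre is not broken and the basic medium avoids ionisation of the electron-rich benzylic position, so the R configuration should be retained.

Step 5
Reactants: 6 4-bromo-2,6-dimethoxyphenol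
Product: 7 2-(benzyloxy)-5-bromo-1,3-dimethoxybenzene
Conditions: BnBr, K2CO3, DMF, 60 °C
Reagents that add atoms: benzyl bromide, BrCc1ccccc1
Why: Williamson etherification of a hindered but acidic phenol; the benzyl group is chosen so that the syringyl hydroxyl is released in the final hydrogenolysis.

Step 6
Reactants: 7 2-(benzyloxy)-5-bromo-1,3-dimethoxybenzene
Product: 8 2-[4-(benzyloxy)-3,5-dimethoxyphenyl]-4,4,5,5-tetramethyl-1,3,2-dioxaborolane
Conditions: B2pin2, PdCl2(dppf) (3 mol %; dppf = 1,1'-bis(diphenylphosphino)ferrocene), KOAc, 1,4-dioxane, 90 °C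
Reagents that add atoms: bis(pinacolato)diboron, CC1(C)OB(OC1(C)C)B1OC(C)(C)C(C)(C)O1
Why: Miyaura borylation; oxidative addition of the aryl bromide to zerovalent palladium, acetate-assisted transmetalation from the diboron reagent and reductive elimination, with KOAc too weak a base to trigger Suzuki homocoupling.

Step 7
Reactants: 5 (1R)-1-[2,4-bis(benzyloxy)-6-(methoxymethoxy)phenyl]ethyl N,N-di(propan-2-yl)carbamate; 8 2-[4-(benzyloxy)-3,5-dimethoxyphenyl]-4,4,5,5-tetramethyl-1,3,2-dioxaborolane
Product: 11 2-{(1R)-1-[2,4-bis(benzyloxy)-6-(methoxymethoxy)phenyl]-1-[4-(benzyloxy)-3,5-dimethoxyphenyl]ethyl}-4,4,5,5-tetramethyl-1,3,2-dioxaborolane, via lithiated carbamate 9 (not isolated), via lithium boronate complex 10 (not isolated)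
Conditions: s-BuLi (1.3 equiv), Et2O, −78 °C, 1 h; 8 (1.5 equiv), −78 °C, 2 h; MgBr2 in MeOH (1 M, 1.5 equiv), −78 °C → rt
Reagents that add atoms: none
Why: s-BuLi binds to the carbamate carbonyl and removes the benzylic hydrogen with retention, giving the dipole-stabilised organolithium 9, which the carbamate oxygen and the ortho oxygens of ring A can hold in place at −78 °C. Organolithium 9 adds to the vacant orbital of boronate 8 from the face that lithium occupied (retention) to give ate complex 10. On addition of MgBr2 in methanol and warming, the electron-rich syringyl group moves from boron to carbon antiperiplanar to the carbamate, which leaves as its metal salt; this 1,2-shift inverts the carbon and forms the bond from the benzylic carbon to C1''. The closest known reaction type is the lithiation and borylation of secondary benzylic carbamates with aryl pinacol boronic esters, a 1,2-metallate rearrangement of Matteson type. No ring is closed. The new fully substituted stereocentre is controlled only by the configuration of 5 through a retention then inversion sequence, which should give the R boronic ester. Two things are needed: deprotonation at the benzylic C–H and not at a ring C–H or a benzyl ether methylene, which the carbamate-directed proximity effect in Et2O without a diamine should secure, and stereospecificity, which rests on keeping 9 cold. MgBr2 activates the leaving group, and methanol protonates any 9 released by reversal before it can racemise and add again.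

Step 8
Reactants: 11 2-{(1R)-1-[2,4-bis(benzyloxy)-6-(methoxymethoxy)phenyl]-1-[4-(benzyloxy)-3,5-dimethoxyphenyl]ethyl}-4,4,5,5-tetramethyl-1,3,2-dioxaborolane
Product: 12 1,5-bis(benzyloxy)-2-[(1R)-1-(4-benzyloxy-3,5-dimethoxyphenyl)ethyl]-3-(methoxymethoxy)benzene
Conditions: CsF (1.5 equiv), H2O (1.1 equiv), 1,4-dioxane, 45 °C
Reagents that add atoms: none
Why: Fluoride-promoted protodeboronation of a tertiary benzylic boronic ester; fluoride adds to boron and the ate complex is protonated at carbon by the single equivalent of water on the face that boron leaves, so boron should be replaced by hydrogen with retention and the R configuration carried into 12. Limiting the water keeps the diaryl-substituted carbon from passing through a free carbanion.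

Step 9
Reactants: 12 1,5-bis(benzyloxy)-2-[(1R)-1-(4-benzyloxy-3,5-dimethoxyphenyl)ethyl]-3-(methoxymethoxy)benzene
Product: 13 3,5-bis(benzyloxy)-2-[(1R)-1-(4-benzyloxy-3,5-dimethoxyphenyl)ethyl]phenol
Conditions: conc. HCl (cat.), MeOH/THF (1:1), 35 °C
Reagents that add atoms: none
Why: Acid-catalysed acetal exchange with methanol removes the phenolic methoxymethyl group far faster than benzyl or methyl aryl ethers react; dilute acid and mild temperature are chosen because the methine on the trioxygenated ring is prone to ipso-protonation under forcing acid.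

Step 10
Reactants: 13 3,5-bis(benzyloxy)-2-[(1R)-1-(4-benzyloxy-3,5-dimethoxyphenyl)ethyl]phenol
Product: 15 4,6-bis(benzyloxy)-3-[(1R)-1-(4-benzyloxy-3,5-dimethoxyphenyl)ethyl]-2-hydroxybenzaldehyde, via ortho-hydroxymethyl phenol 14 (not isolated)
Conditions: MgCl2 (anhydrous), Et3N, (CH2O)n, MeCN, reflux; 1 M HCl work-up
Reagents that add atoms: formaldehyde (from paraformaldehyde), C=O
Why: Magnesium-mediated ortho-formylation (Casnati–Skattebøl reaction); the magnesium phenoxide delivers formaldehyde to the only open ortho position, and salicyl alcohol 14 is oxidised in the flask by hydride transfer to a second formaldehyde. The C–H between the two benzyloxy groups is para to the phenoxide and is not reached by the chelated electrophile, which fixes the side chain at the future C8.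

Step 11
Reactants: 15 4,6-bis(benzyloxy)-3-[(1R)-1-(4-benzyloxy-3,5-dimethoxyphenyl)ethyl]-2-hydroxybenzaldehyde
Product: 16 2-(benzyloxy)-1-{4,6-bis(benzyloxy)-3-[(1R)-1-(4-benzyloxy-3,5-dimethoxyphenyl)ethyl]-2-hydroxyphenyl}ethan-1-ol (both epimers at the carbinol carbon)
Conditions: BnOCH2MgCl (3 equiv; from BnOCH2Cl, Mg, HgCl2 cat.), THF, −20 → 0 °C; aq NH4Cl
Reagents that add atoms: (benzyloxymethyl)magnesium chloride, Cl[Mg]COCc1ccccc1 (prepared from benzyl chloromethyl ether, ClCOCc1ccccc1)
Why: Grignard addition to a salicylaldehyde; the first equivalent forms the magnesium phenoxide, which chelates the formyl group, and a further equivalent adds the benzyloxymethyl carbon that becomes C3 with its oxygen already in place. The new carbinol centre forms as a mixture of epimers, which does not matter because it is oxidised in step 12.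

Step 12
Reactants: 16 2-(benzyloxy)-1-{4,6-bis(benzyloxy)-3-[(1R)-1-(4-benzyloxy-3,5-dimethoxyphenyl)ethyl]-2-hydroxyphenyl}ethan-1-ol
Product: 17 2-(benzyloxy)-1-{4,6-bis(benzyloxy)-3-[(1R)-1-(4-benzyloxy-3,5-dimethoxyphenyl)ethyl]-2-hydroxyphenyl}ethan-1-one
Conditions: MnO2 (activated, excess), CH2Cl2, rt
Reagents that add atoms: none
Why: MnO2 oxidises the electron-rich benzylic alcohol under neutral heterogeneous conditions, which avoids acid-induced ortho-quinone methide formation and leaves the phenol, the benzyl ethers and the methine alone; the ketone formed is stabilised by the hydrogen bond from the ortho hydroxyl.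

Step 13
Reactants: 18 4-(benzyloxy)-3-methoxybenzoic acid
Product: 19 4-(benzyloxy)-3-methoxybenzoyl chloride
Conditions: (COCl)2, DMF (cat.), CH2Cl2, 0 °C → rt
Reagents that add atoms: oxalyl chloride, O=C(Cl)C(=O)Cl
Why: Acid chloride formation through the catalytic chloroiminium species from DMF; the by-products are gases and the crude chloride is used directly.

Step 14
Reactants: 17 2-(benzyloxy)-1-{4,6-bis(benzyloxy)-3-[(1R)-1-(4-benzyloxy-3,5-dimethoxyphenyl)ethyl]-2-hydroxyphenyl}ethan-1-one; 19 4-(benzyloxy)-3-methoxybenzoyl chloride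
Product: 20 3,5-bis(benzyloxy)-2-[2-(benzyloxy)acetyl]-6-[(1R)-1-(4-benzyloxy-3,5-dimethoxyphenyl)ethyl]phenyl 4-(benzyloxy)-3-methoxybenzoate
Conditions: Et3N, DMAP (cat.), CH2Cl2, 0 °C → rt
Reagents that add atoms: none
Why: DMAP-catalysed O-acylation; the acylpyridinium ion is reactive enough for a chelated phenol flanked by the ketone and the C8 side chain, and the ester places ring B and the future C2 on the oxygen that becomes O1.

Step 15
Reactants: 20 3,5-bis(benzyloxy)-2-[2-(benzyloxy)acetyl]-6-[(1R)-1-(4-benzyloxy-3,5-dimethoxyphenyl)ethyl]phenyl 4-(benzyloxy)-3-methoxybenzoate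
Product: 21 2-(benzyloxy)-1-{4,6-bis(benzyloxy)-3-[(1R)-1-(4-benzyloxy-3,5-dimethoxyphenyl)ethyl]-2-hydroxyphenyl}-3-[4-(benzyloxy)-3-methoxyphenyl]propane-1,3-dione (epimers at C2 of the dione and enol tautomers)
Conditions: LiN(SiMe3)2 (3 equiv), THF, −78 → −10 °C; aq NH4Cl
Reagents that add atoms: none
Why: Baker–Venkataraman rearrangement; the lithium enolate of the α-benzyloxy ketone attacks the neighbouring aryl ester through a six-membered transition state and the aroyl group moves from oxygen to carbon, which creates the C2–C3 bond. The amide base is far too weak to remove the methine hydrogen, which is also not conjugated to the carbonyl, so the stereocentre is safe.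

Step 16
Reactants: 21 2-(benzyloxy)-1-{4,6-bis(benzyloxy)-3-[(1R)-1-(4-benzyloxy-3,5-dimethoxyphenyl)ethyl]-2-hydroxyphenyl}-3-[4-(benzyloxy)-3-methoxyphenyl]propane-1,3-dione
Product: 23 3,5,7-tris(benzyloxy)-2-[4-(benzyloxy)-3-methoxyphenyl]-8-[(1R)-1-(4-benzyloxy-3,5-dimethoxyphenyl)ethyl]-4H-chromen-4-one, via cyclic hemiketal 22 (not isolated)
Conditions: TsOH·H2O (0.2 equiv), toluene, 80 °C
Reagents that add atoms: none
Why: Acid-catalysed cyclodehydration; the phenol adds to the ring B ketone to give hemiketal 22 and loss of water gives the pyranone, closing ring C at O1–C2. The acylated ring A is deactivated towards ipso-protonation, so the C8–methine bond should survive catalytic sulfonic acid.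

Step 17
Reactants: 23 3,5,7-tris(benzyloxy)-2-[4-(benzyloxy)-3-methoxyphenyl]-8-[(1R)-1-(4-benzyloxy-3,5-dimethoxyphenyl)ethyl]-4H-chromen-4-one
Product: 24 3,5,7-trihydroxy-2-(4-hydroxy-3-methoxyphenyl)-8-[(1R)-1-(4-hydroxy-3,5-dimethoxyphenyl)ethyl]-4H-chromen-4-one (CNP0261887.1)
Conditions: H2 (1 atm), 10% Pd/C, THF/MeOH (1:1), rt
Reagents that add atoms: none
Why: Hydrogenolysis of the five aryl benzyl ethers over palladium on carbon; methyl ethers, the chromone double bond and the diarylmethine C–C bonds are inert at one atmosphere and room temperature, so the stereocentre set in steps 3 and 7 reaches the target unchanged.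

## Compound list

1 | 2,4,6-trihydroxyacetophenone (phloroacetophenone) | CC(=O)c1c(O)cc(O)cc1O | starting material
2 | 1-[2,4-bis(benzyloxy)-6-hydroxyphenyl]ethan-1-one | CC(=O)c1c(O)cc(OCc2ccccc2)cc1OCc1ccccc1 | intermediate
3 | 1-[2,4-bis(benzyloxy)-6-(methoxymethoxy)phenyl]ethan-1-one | CC(=O)c1c(OCOC)cc(OCc2ccccc2)cc1OCc1ccccc1 | intermediate
4 | (1R)-1-[2,4-bis(benzyloxy)-6-(methoxymethoxy)phenyl]ethan-1-ol | COCOc1cc(OCc2ccccc2)cc(OCc2ccccc2)c1[C@@H](C)O | intermediate
5 | (1R)-1-[2,4-bis(benzyloxy)-6-(methoxymethoxy)phenyl]ethyl N,N-di(propan-2-yl)carbamate | COCOc1cc(OCc2ccccc2)cc(OCc2ccccc2)c1[C@@H](C)OC(=O)N(C(C)C)C(C)C | intermediate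
6 | 4-bromo-2,6-dimethoxyphenol | COc1cc(Br)cc(OC)c1O | starting material
7 | 2-(benzyloxy)-5-bromo-1,3-dimethoxybenzene | COc1cc(Br)cc(OC)c1OCc1ccccc1 | intermediate
8 | 2-[4-(benzyloxy)-3,5-dimethoxyphenyl]-4,4,5,5-tetramethyl-1,3,2-dioxaborolane | COc1cc(B2OC(C)(C)C(C)(C)O2)cc(OC)c1OCc1ccccc1 | intermediate
9 | lithiated carbamate of 5, lithium in place of the benzylic hydrogen with retention (not isolated) | COCOc1cc(OCc2ccccc2)cc(OCc2ccccc2)c1[C@@]([Li])(C)OC(=O)N(C(C)C)C(C)C | intermediate
10 | lithium boronate (ate) complex of 9 with 8, boron in place of lithium with retention (not isolated) | [Li+].COCOc1cc(OCc2ccccc2)cc(OCc2ccccc2)c1[C@@]([B-]1(OC(C)(C)C(C)(C)O1)c1cc(OC)c(OCc2ccccc2)c(OC)c1)(C)OC(=O)N(C(C)C)C(C)C | intermediate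
11 | 2-{(1R)-1-[2,4-bis(benzyloxy)-6-(methoxymethoxy)phenyl]-1-[4-(benzyloxy)-3,5-dimethoxyphenyl]ethyl}-4,4,5,5-tetramethyl-1,3,2-dioxaborolane | COCOc1cc(OCc2ccccc2)cc(OCc2ccccc2)c1[C@](B1OC(C)(C)C(C)(C)O1)(C)c1cc(OC)c(OCc2ccccc2)c(OC)c1 | intermediate
12 | 1,5-bis(benzyloxy)-2-[(1R)-1-(4-benzyloxy-3,5-dimethoxyphenyl)ethyl]-3-(methoxymethoxy)benzene | COCOc1cc(OCc2ccccc2)cc(OCc2ccccc2)c1[C@H](C)c1cc(OC)c(OCc2ccccc2)c(OC)c1 | intermediate
13 | 3,5-bis(benzyloxy)-2-[(1R)-1-(4-benzyloxy-3,5-dimethoxyphenyl)ethyl]phenol | Oc1cc(OCc2ccccc2)cc(OCc2ccccc2)c1[C@H](C)c1cc(OC)c(OCc2ccccc2)c(OC)c1 | intermediate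
14 | 3,5-bis(benzyloxy)-2-[(1R)-1-(4-benzyloxy-3,5-dimethoxyphenyl)ethyl]-6-(hydroxymethyl)phenol, present as its magnesium salt (not isolated) | OCc1c(O)c([C@H](C)c2cc(OC)c(OCc3ccccc3)c(OC)c2)c(OCc2ccccc2)cc1OCc1ccccc1 | intermediate
15 | 4,6-bis(benzyloxy)-3-[(1R)-1-(4-benzyloxy-3,5-dimethoxyphenyl)ethyl]-2-hydroxybenzaldehyde | O=Cc1c(O)c([C@H](C)c2cc(OC)c(OCc3ccccc3)c(OC)c2)c(OCc2ccccc2)cc1OCc1ccccc1 | intermediate
16 | 2-(benzyloxy)-1-{4,6-bis(benzyloxy)-3-[(1R)-1-(4-benzyloxy-3,5-dimethoxyphenyl)ethyl]-2-hydroxyphenyl}ethan-1-ol, both epimers at the carbinol carbon | OC(COCc1ccccc1)c1c(O)c([C@H](C)c2cc(OC)c(OCc3ccccc3)c(OC)c2)c(OCc2ccccc2)cc1OCc1ccccc1 | intermediate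
17 | 2-(benzyloxy)-1-{4,6-bis(benzyloxy)-3-[(1R)-1-(4-benzyloxy-3,5-dimethoxyphenyl)ethyl]-2-hydroxyphenyl}ethan-1-one | O=C(COCc1ccccc1)c1c(O)c([C@H](C)c2cc(OC)c(OCc3ccccc3)c(OC)c2)c(OCc2ccccc2)cc1OCc1ccccc1 | intermediate
18 | 4-(benzyloxy)-3-methoxybenzoic acid | COc1cc(C(=O)O)ccc1OCc1ccccc1 | starting material
19 | 4-(benzyloxy)-3-methoxybenzoyl chloride | COc1cc(C(=O)Cl)ccc1OCc1ccccc1 | intermediate
20 | 3,5-bis(benzyloxy)-2-[2-(benzyloxy)acetyl]-6-[(1R)-1-(4-benzyloxy-3,5-dimethoxyphenyl)ethyl]phenyl 4-(benzyloxy)-3-methoxybenzoate | O=C(COCc1ccccc1)c1c(OC(=O)c2ccc(OCc3ccccc3)c(OC)c2)c([C@H](C)c2cc(OC)c(OCc3ccccc3)c(OC)c2)c(OCc2ccccc2)cc1OCc1ccccc1 | intermediate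
21 | 2-(benzyloxy)-1-{4,6-bis(benzyloxy)-3-[(1R)-1-(4-benzyloxy-3,5-dimethoxyphenyl)ethyl]-2-hydroxyphenyl}-3-[4-(benzyloxy)-3-methoxyphenyl]propane-1,3-dione, epimers at C2 of the dione | O=C(c1ccc(OCc2ccccc2)c(OC)c1)C(OCc1ccccc1)C(=O)c1c(O)c([C@H](C)c2cc(OC)c(OCc3ccccc3)c(OC)c2)c(OCc2ccccc2)cc1OCc1ccccc1 | intermediate
22 | 3,5,7-tris(benzyloxy)-2-[4-(benzyloxy)-3-methoxyphenyl]-8-[(1R)-1-(4-benzyloxy-3,5-dimethoxyphenyl)ethyl]-2-hydroxy-2,3-dihydro-4H-chromen-4-one, mixture at C2 and C3 (not isolated) | O=C1C(OCc2ccccc2)C(O)(c2ccc(OCc3ccccc3)c(OC)c2)Oc2c([C@H](C)c3cc(OC)c(OCc4ccccc4)c(OC)c3)c(OCc3ccccc3)cc(OCc3ccccc3)c12 | intermediate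
23 | 3,5,7-tris(benzyloxy)-2-[4-(benzyloxy)-3-methoxyphenyl]-8-[(1R)-1-(4-benzyloxy-3,5-dimethoxyphenyl)ethyl]-4H-chromen-4-one | COc1cc(-c2oc3c([C@H](C)c4cc(OC)c(OCc5ccccc5)c(OC)c4)c(OCc4ccccc4)cc(OCc4ccccc4)c3c(=O)c2OCc2ccccc2)ccc1OCc1ccccc1 | intermediate
24 | 3,5,7-trihydroxy-2-(4-hydroxy-3-methoxyphenyl)-8-[(1R)-1-(4-hydroxy-3,5-dimethoxyphenyl)ethyl]-4H-chromen-4-one | COc1cc(-c2oc3c([C@H](C)c4cc(OC)c(O)c(OC)c4)c(O)cc(O)c3c(=O)c2O)ccc1O | target

## Step count and least certain steps

Total: 17 steps. Longest linear sequence: 14 steps (steps 1–4, 7–12 and 14–17).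

**Step 7 (key step).** Three processes may spoil it.
- Deprotonation at the wrong site. In a di-ortho-substituted arene the benzylic C–H lies near the ring plane and is poorly aligned with the π system, so s-BuLi may instead attack the ring C–H next to the methoxymethoxy group or a benzyl ether methylene.
- Slow and reversible addition of the congested organolithium 9 to 8, so that 9 is released on warming and racemises or is quenched.
- Ionisation of the very electron-rich benzylic C–O bond of 10 ahead of the shift, with loss of stereospecificity.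

Fallback (sets out from 7 and, for the boron partner, from purchased material; returns at 11): the roles of the two arenes are exchanged so that the unhindered syringyl carbinol carries the carbamate. Bromine–lithium exchange on 7 (n-BuLi, THF, −78 °C) gives [4-(benzyloxy)-3,5-dimethoxyphenyl]lithium F1. Acylation with N-methoxy-N-methylacetamide gives 1-[4-(benzyloxy)-3,5-dimethoxyphenyl]ethan-1-one F2. Reduction with (R)-Me-CBS and BH3·SMe2 gives (1S)-1-[4-(benzyloxy)-3,5-dimethoxyphenyl]ethan-1-ol F3, and NaH with iPr2NCOCl gives (1S)-1-[4-(benzyloxy)-3,5-dimethoxyphenyl]ethyl N,N-di(propan-2-yl)carbamate F4. Commercial 3,5-bis(benzyloxy)phenol F5 is converted with NaH and MOMCl into 1,3-bis(benzyloxy)-5-(methoxymethoxy)benzene F6. This is lithiated between the methoxymethoxy and a benzyloxy group (n-BuLi, THF, 0 °C) to [2,4-bis(benzyloxy)-6-(methoxymethoxy)phenyl]lithium F7 and borylated with 2-isopropoxy-4,4,5,5-tetramethyl-1,3,2-dioxaborolane to 2-[2,4-bis(benzyloxy)-6-(methoxymethoxy)phenyl]-4,4,5,5-tetramethyl-1,3,2-dioxaborolane F8. Lithiation of F4 (s-BuLi, Et2O, −78 °C) gives the lithiated syringyl carbamate F9, addition of F8 gives the lithium boronate complex F10, and the MgBr2/MeOH-assisted shift of the ring A aryl group gives 11. Because the aryl group fixed on carbon and the one that migrates are exchanged, the S carbamate is required to reach the same R boronic ester. All of this is the known lithiation and borylation chemistry, applied to a benzylic carbamate without ortho substituents.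

**Step 3.** Facial selectivity may be poor and turnover slow, because the di-ortho-substituted aryl ketone is twisted out of conjugation and its ortho oxygens can bind borane. Optical purity of 4 may also be lost by acid-catalysed ionisation during work-up or chromatography.

Fallback (sets out from 3, returns at 5): reduction of 3 with NaBH4 in MeOH/THF gives racemic 1-[2,4-bis(benzyloxy)-6-(methoxymethoxy)phenyl]ethan-1-ol F11. Carbamoylation as in step 4 gives racemic 1-[2,4-bis(benzyloxy)-6-(methoxymethoxy)phenyl]ethyl N,N-di(propan-2-yl)carbamate F12. This robust, non-ionisable compound is resolved by preparative supercritical-fluid chromatography on an amylose tris(3,5-dimethylphenylcarbamate) phase to supply 5.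

**Step 10.** Intermediate 14 may react, through its quinone methide, with a second molecule of the electron-rich phenol at the C–H para to the phenoxide and give diarylmethane oligomers. The formylation itself may be slow because the only open ortho position is flanked by a benzyloxy group.

Fallback (sets out from 13, returns at 15): boronic-acid-templated ortho-hydroxymethylation (Nagata reaction) with PhB(OH)2 and paraformaldehyde, with catalytic propionic acid in toluene under water removal, gives 5,7-bis(benzyloxy)-8-[(1R)-1-(4-benzyloxy-3,5-dimethoxyphenyl)ethyl]-2-phenyl-4H-1,3,2-benzodioxaborinine F13. In F13 the hydroxymethyl carbon is tied up and cannot alkylate a second arene. Transesterification with propane-1,3-diol releases 14, now isolated, and MnO2 in CH2Cl2 oxidises it to 15.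

**Step 11.** Addition to the phenoxide-deactivated aldehyde may stall, and the ortho-hydroxybenzylic alcohol 16 may lose water to an ortho-quinone methide during work-up.

Fallback (sets out from 15, returns at 17): the phenol is masked again. MOMCl and iPr2NEt give 4,6-bis(benzyloxy)-3-[(1R)-1-(4-benzyloxy-3,5-dimethoxyphenyl)ethyl]-2-(methoxymethoxy)benzaldehyde F14. Addition of BnOCH2MgCl (1.3 equiv) gives 2-(benzyloxy)-1-{4,6-bis(benzyloxy)-3-[(1R)-1-(4-benzyloxy-3,5-dimethoxyphenyl)ethyl]-2-(methoxymethoxy)phenyl}ethan-1-ol F15. Dess–Martin periodinane buffered with NaHCO3 gives 2-(benzyloxy)-1-{4,6-bis(benzyloxy)-3-[(1R)-1-(4-benzyloxy-3,5-dimethoxyphenyl)ethyl]-2-(methoxymethoxy)phenyl}ethan-1-one F16. Dilute HCl in MeOH then removes the acetal, which is activated by the neighbouring ketone, to give 17.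

## Further compounds

F1 | step 7 | [4-(benzyloxy)-3,5-dimethoxyphenyl]lithium | [Li]c1cc(OC)c(OCc2ccccc2)c(OC)c1
F2 | step 7 | 1-[4-(benzyloxy)-3,5-dimethoxyphenyl]ethan-1-one | CC(=O)c1cc(OC)c(OCc2ccccc2)c(OC)c1
F3 | step 7 | (1S)-1-[4-(benzyloxy)-3,5-dimethoxyphenyl]ethan-1-ol | C[C@H](O)c1cc(OC)c(OCc2ccccc2)c(OC)c1
F4 | step 7 | (1S)-1-[4-(benzyloxy)-3,5-dimethoxyphenyl]ethyl N,N-di(propan-2-yl)carbamate | C[C@H](OC(=O)N(C(C)C)C(C)C)c1cc(OC)c(OCc2ccccc2)c(OC)c1
F5 | step 7 | 3,5-bis(benzyloxy)phenol | Oc1cc(OCc2ccccc2)cc(OCc2ccccc2)c1
F6 | step 7 | 1,3-bis(benzyloxy)-5-(methoxymethoxy)benzene | COCOc1cc(OCc2ccccc2)cc(OCc2ccccc2)c1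
F7 | step 7 | [2,4-bis(benzyloxy)-6-(methoxymethoxy)phenyl]lithium | COCOc1cc(OCc2ccccc2)cc(OCc2ccccc2)c1[Li]
F8 | step 7 | 2-[2,4-bis(benzyloxy)-6-(methoxymethoxy)phenyl]-4,4,5,5-tetramethyl-1,3,2-dioxaborolane | COCOc1cc(OCc2ccccc2)cc(OCc2ccccc2)c1B1OC(C)(C)C(C)(C)O1
F9 | step 7 | lithiated syringyl carbamate (lithium in place of the benzylic hydrogen of F4, retention) | C[C@]([Li])(OC(=O)N(C(C)C)C(C)C)c1cc(OC)c(OCc2ccccc2)c(OC)c1
F10 | step 7 | lithium boronate complex of F9 with F8 | [Li+].COCOc1cc(OCc2ccccc2)cc(OCc2ccccc2)c1[B-]1(OC(C)(C)C(C)(C)O1)[C@@](C)(OC(=O)N(C(C)C)C(C)C)c1cc(OC)c(OCc2ccccc2)c(OC)c1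
F11 | step 3 | racemic 1-[2,4-bis(benzyloxy)-6-(methoxymethoxy)phenyl]ethan-1-ol | COCOc1cc(OCc2ccccc2)cc(OCc2ccccc2)c1C(C)O
F12 | step 3 | racemic 1-[2,4-bis(benzyloxy)-6-(methoxymethoxy)phenyl]ethyl N,N-di(propan-2-yl)carbamate | COCOc1cc(OCc2ccccc2)cc(OCc2ccccc2)c1C(C)OC(=O)N(C(C)C)C(C)C
F13 | step 10 | 5,7-bis(benzyloxy)-8-[(1R)-1-(4-benzyloxy-3,5-dimethoxyphenyl)ethyl]-2-phenyl-4H-1,3,2-benzodioxaborinine | C1OB(c2ccccc2)Oc2c1c(OCc1ccccc1)cc(OCc1ccccc1)c2[C@H](C)c1cc(OC)c(OCc2ccccc2)c(OC)c1
F14 | step 11 | 4,6-bis(benzyloxy)-3-[(1R)-1-(4-benzyloxy-3,5-dimethoxyphenyl)ethyl]-2-(methoxymethoxy)benzaldehyde | O=Cc1c(OCOC)c([C@H](C)c2cc(OC)c(OCc3ccccc3)c(OC)c2)c(OCc2ccccc2)cc1OCc1ccccc1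
F15 | step 11 | 2-(benzyloxy)-1-{4,6-bis(benzyloxy)-3-[(1R)-1-(4-benzyloxy-3,5-dimethoxyphenyl)ethyl]-2-(methoxymethoxy)phenyl}ethan-1-ol, both epimers at the carbinol carbon | OC(COCc1ccccc1)c1c(OCOC)c([C@H](C)c2cc(OC)c(OCc3ccccc3)c(OC)c2)c(OCc2ccccc2)cc1OCc1ccccc1
F16 | step 11 | 2-(benzyloxy)-1-{4,6-bis(benzyloxy)-3-[(1R)-1-(4-benzyloxy-3,5-dimethoxyphenyl)ethyl]-2-(methoxymethoxy)phenyl}ethan-1-one | O=C(COCc1ccccc1)c1c(OCOC)c([C@H](C)c2cc(OC)c(OCc3ccccc3)c(OC)c2)c(OCc2ccccc2)cc1OCc1ccccc1
A1 | alternative 1 | 4,6-bis(benzyloxy)-2-{1-[4-(benzyloxy)-3-methoxyphenyl]-2-oxoethoxy}-3-[(1R)-1-(4-benzyloxy-3,5-dimethoxyphenyl)ethyl]benzaldehyde | O=CC(c1ccc(OCc2ccccc2)c(OC)c1)Oc1c([C@H](C)c2cc(OC)c(OCc3ccccc3)c(OC)c2)c(OCc2ccccc2)cc(OCc2ccccc2)c1C=O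
A2 | alternative 1 | 5,7-bis(benzyloxy)-2-[4-(benzyloxy)-3-methoxyphenyl]-8-[(1R)-1-(4-benzyloxy-3,5-dimethoxyphenyl)ethyl]-3-hydroxy-2,3-dihydro-4H-chromen-4-one, mixture at C2 and C3 | O=C1C(O)C(c2ccc(OCc3ccccc3)c(OC)c2)Oc2c([C@H](C)c3cc(OC)c(OCc4ccccc4)c(OC)c3)c(OCc3ccccc3)cc(OCc3ccccc3)c12
A3 | alternative 2 | 3,5,7-tris(benzyloxy)-2-[4-(benzyloxy)-3-methoxyphenyl]-8-[1-(4-benzyloxy-3,5-dimethoxyphenyl)ethenyl]-4H-chromen-4-one | COc1cc(-c2oc3c(C(=C)c4cc(OC)c(OCc5ccccc5)c(OC)c4)c(OCc4ccccc4)cc(OCc4ccccc4)c3c(=O)c2OCc2ccccc2)ccc1OCc1ccccc1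
A4 | alternative 2 | 3,5,7-tris(benzyloxy)-2-[4-(benzyloxy)-3-methoxyphenyl]-8-[(1R)-1-(4-benzyloxy-3,5-dimethoxyphenyl)ethyl]-4H-chromen-4-one (identical with 23) | COc1cc(-c2oc3c([C@H](C)c4cc(OC)c(OCc5ccccc5)c(OC)c4)c(OCc4ccccc4)cc(OCc4ccccc4)c3c(=O)c2OCc2ccccc2)ccc1OCc1ccccc1
A5 | alternative 3 | 3-(benzyloxy)cyclobut-2-en-1-one | O=C1C=C(OCc2ccccc2)C1
A6 | alternative 3 | {[(3R)-3-(4-benzyloxy-3,5-dimethoxyphenyl)but-1-yn-1-yl]oxy}tri(propan-2-yl)silane | CC(C)[Si](C(C)C)(C(C)C)OC#C[C@H](C)c1cc(OC)c(OCc2ccccc2)c(OC)c1
A7 | alternative 3 | 5-(benzyloxy)-2-[(1R)-1-(4-benzyloxy-3,5-dimethoxyphenyl)ethyl]-3-{[tri(propan-2-yl)silyl]oxy}phenol | Oc1cc(OCc2ccccc2)cc(O[Si](C(C)C)(C(C)C)C(C)C)c1[C@H](C)c1cc(OC)c(OCc2ccccc2)c(OC)c1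
A8 | alternative 3 | methyl (2R)-2-[4-(benzyloxy)-3,5-dimethoxyphenyl]propanoate | COC(=O)[C@H](C)c1cc(OC)c(OCc2ccccc2)c(OC)c1
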